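I began with the lag.

| flask | starting material | gas | temperature | remark | time |
|---|---|---|---|---|---|
| elm | 0.0034 M (in portions, 4) | 0.65 mM (held) | 35 °C | run made earlier; portions every 1.0 min |  |
| oak | 0.011 M (in portions, 4) | 0.65 mM (held) | 46 °C | run made earlier; portions every 1.0 min |  |
| epsilon | 0.0040 M | 0.65 mM | 40 °C | everything together at the start | 4.0 min |
| delta | 0.012 M (in portions, 4) | 0.65 mM (held) | 40 °C | the portions of starting material follow each other after 1.0 min, the first at the start | 4.0 min |

| run | time / s | target / % |
|---|---|---|
| elm | 15.0 | 0 |
| elm | 40.0 | 2.4 |
| elm | 80.0 | 6.6 |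
| elm | 120 | 12.2 |
| oak | 15.0 | 1.6 |
| oak | 40.0 | 6.7 |
| oak | 80.0 | 13.6 |
| oak | 120 | 21.4 |

(standard deviation of a reading: 0.5 percentage points)

1. the flask that ends with the higher amount of target, in percent of the starting material charged, or "neither" when 2 percentage points or less lies between them (epsilon / delta / neither)
2. final target, as a percentage of the starting material charged, in epsilon
3. final target, as a percentage of the starting material charged, in delta

- at the start none of the gas is in solution

In the oak run, the line through the first two readings put the first target at 7.16 s, while the elm run still read 0 % at 15.0 s. Between the two temperatures I placed a lag of 10.7 s for 40 °C.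

While the first portion stood alone, target grew by 0.230 min⁻¹ of that portion in elm and 0.490 min⁻¹ in oak. These readings carry their scatter. Interpolated on a logarithmic scale, they gave a pseudo-first-order constant of 0.325 min⁻¹ at 40 °C.

Over the later readings, the oak slope fell to 0.110 min⁻¹ of the whole charge from 0.122 min⁻¹, whereas the elm slope rose to 0.0735 min⁻¹ from 0.0576 min⁻¹. So I supposed a bend somewhere between the elm portion, 0.850 mM, and the oak portion, though the two runs differ in temperature. For my reckoning I set the crossing concentration at the oak portion, 2.75 mM, which was a choice and not a reading: in this picture the rate stands still above it and follows [starting material] below it. This gave 0.893 mM min⁻¹ for the ceiling rate, the constant times the crossing concentration.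

I drew epsilon flat through the lag, then straight at 0.223 min⁻¹ of its charge. Its knee came at 1.58 min, where [starting material] reached the crossing. The curve then bent towards the whole charge and stood at 68.7 % at 4.0 min. Delta, refilled by 3.00 mM per portion, more than the crossing concentration, I held on the ceiling, which gave 28.4 %.

The forecast named epsilon, with 60 % and 23 %: “Near-zero-order kinetics favour the dilute flask.” My two figures stood higher.

The flasks gave epsilon as the higher, with 63.2 % in epsilon and 30.3 % in delta.

    starting material + reagent → intermediate (k = 16.0 M⁻¹ s⁻¹, Ea = 51.0 kJ mol⁻¹)
    intermediate → target (k = 0.0310 s⁻¹, Ea = 83.0 kJ mol⁻¹)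
    starting material + target → side product (k = 2.10 M⁻¹ s⁻¹, Ea = 62.0 kJ mol⁻¹)
    gas ⇌ reagent, rate k4*(csat - [reagent]) (kL = 2.30 s⁻¹)
    (constants at 40 °C)

Delta ended 1.9 percentage points above my reckoning, and epsilon 5.5 points below it, with side product at 30.6 % in epsilon. The ceiling belonged to my reckoning and stands nowhere in the equations; reagent in delta stood at 6.42 × 10⁻⁴ M at 4.00 min, with side product at 46.8 %. The neighbour is epsilon stopped at 1.0 min, earlier than the knee. The ceiling rate, applied after the lag and divided by the charge, gives 18.3 % there. That stopped flask held 23.3 % target, with 51.9 % starting material.

(The data stem from a simulated flask for an exercise; scatter was added.)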